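**Plan**

- Retrosynthesis: the p-hydroxybenzoate ester is cut first. The oxolane (O1, C2 aryl, C3 side chain, C4 benzylidene, C5 H2) is then cut in one stroke at O1–C5 and C3–C4. This gives a C3–C2–O1 unit (an α-bromo-β-hydroxy imide, with the C3 side chain at the acyl level) and a C4–C5 unit (the terminal C=C of an arylallene). Both units go back to vanillin.
- Forward: vanillin silyl ether gives (a) the arylallene and (b) the Evans aldol adduct with a bromoacetyl oxazolidinone. A photoredox radical–polar annulation joins them and builds the only ring together with the exocyclic alkene. Reductive loss of the auxiliary gives the CH2OH group, followed by esterification and desilylation.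
- Enabling feature: C4 is an sp2 ring carbon between the ring CH2 (C5) and an exocyclic CH carrying an electron-rich guaiacyl ring. The array C5–C4=CH–Ar is therefore an arylallene in disguise: a radical adds at its central carbon and the resulting allyl system is electrophilic at CH2. O1–C2–C3 is an aldol unit whose C3 can carry a radical while its side-chain carbon is an acyl group.
- Stereochemistry: C2 comes from the auxiliary-controlled syn-aldol. C3 comes from 1,2-induction (allylic strain) in the radical addition and gives the 2,3-trans ring. The (Z)-benzylidene comes from the way the allyl system forms, and it is also the less strained isomer.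

Key step: step 6

Assumption: the benzylidene is taken as drawn, Z, with the aryl group on the side of the ring O–CH2. Abbreviations: TIPS = tri(propan-2-yl)silyl; Ar = 3-methoxy-4-(TIPS-oxy)phenyl; Xc = (4R)-4-benzyl-2-oxo-1,3-oxazolidin-3-yl; NBSH = 2-nitrobenzenesulfonohydrazide.

**Step 1**
Reactants: 1 vanillin
Product: 2 3-methoxy-4-(TIPS-oxy)benzaldehyde (ArCHO)
Conditions: TIPSCl, imidazole, DMF, rt
Reagents that add atoms: TIPSCl, CC(C)[Si](Cl)(C(C)C)C(C)C
Why: Imidazole-promoted O-silylation masks the phenol for the Grignard, boron enolate and hydride steps, and the aryl TIPS ether is later removed by buffered fluoride.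

**Step 2**
Reactants: 2 ArCHO
Product: 3 racemic 1-Ar-prop-2-yn-1-ol
Conditions: ethynylmagnesium bromide, THF, 0 °C; aqueous work-up
Reagents that add atoms: ethynylmagnesium bromide, C#C[Mg]Br
Why: Grignard 1,2-addition to the aldehyde gives the propargylic alcohol; its carbinol centre is racemic and is destroyed in step 3.

**Step 3**
Reactants: 3 racemic 1-Ar-prop-2-yn-1-ol
Product: 6 [2-methoxy-4-(propa-1,2-dien-1-yl)phenoxy]tri(propan-2-yl)silane (ArCH=C=CH2), via sulfonylhydrazine adduct 4 (not isolated), via propargylic diazene 5 (not isolated)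
Conditions: NBSH, PPh3, DEAD, THF, −15 °C, then rt
Reagents that add atoms: none
Why: Myers allene synthesis, in which Mitsunobu alkylation of NBSH at the sulfonylated nitrogen gives 4, loss of 2-nitrobenzenesulfinic acid gives the diazene 5, and its retro-ene loss of N2 places hydrogen on the alkyne terminus to give the achiral terminal allene.

**Step 4**
Reactants: 7 (R)-4-benzyl-1,3-oxazolidin-2-one
Product: 9 (R)-4-benzyl-3-(bromoacetyl)-1,3-oxazolidin-2-one, via N-lithio oxazolidinone 8 (not isolated)
Conditions: n-BuLi, THF, −78 °C; then bromoacetyl bromide, −78 °C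
Reagents that add atoms: bromoacetyl bromide, O=C(Br)CBr
Why: N-acylation of the lithiated oxazolidinone at the acyl bromide carbon, which is faster than alkylation at CH2Br, installs the auxiliary that controls the carbinol centre.

**Step 5**
Reactants: 9 (R)-4-benzyl-3-(bromoacetyl)-1,3-oxazolidin-2-one, 2 ArCHO
Product: 11 (4R)-4-benzyl-3-[(2R,3S)-2-bromo-3-hydroxy-3-Ar-propanoyl]-1,3-oxazolidin-2-one, via dibutylboron Z-enolate 10 (not isolated)
Conditions: Bu2BOTf, Et3N, CH2Cl2, −78 to 0 °C; then 2, −78 to 0 °C; pH 7 buffer, MeOH, H2O2, 0 °C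
Reagents that add atoms: none
Why: Evans syn-aldol addition, in which the Z-boron enolate reacts through a closed chair (Zimmerman–Traxler) transition state on the face away from the benzyl group of the (R)-auxiliary, setting the carbinol centre S (the later C2 of the oxolane) and the bromine-bearing centre R (2,3-syn; this second centre is erased in step 6).

**Step 6**
Reactants: 11 bromohydrin imide, 6 ArCH=C=CH2
Product: 13 (4R)-4-benzyl-3-{[(2R,3R,4Z)-2-Ar-4-(Ar-methylidene)oxolan-3-yl]carbonyl}-1,3-oxazolidin-2-one, via allylic bromide 12 (not isolated)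
Conditions: fac-Ir(ppy)3 (tris(2-phenylpyridinato)iridium, 1 mol %), 2,6-lutidine, degassed MeCN, 450 nm LEDs, rt; then 50 °C in the dark
Reagents that add atoms: none
Why: Proposed new method: the photoexcited iridium complex should reduce the C–Br bond of 11 to an electrophilic α-acyl radical, which adds to the central carbon of the electron-rich allene 6 (bond C3–C4 of the oxolane) to give a benzylic radical that relaxes to the 1-aryl-allyl radical, and the tetravalent iridium complex formed in the first event oxidises this to the allyl cation, which bromide captures at its CH2 end to give the cinnamyl-type bromide 12 (overall an atom-transfer radical addition). The free hydroxyl of 12 then displaces the primary allylic bromide and closes the only ring by a 5-exo-tet O-alkylation (bond O1–C5), with 2,6-lutidine taking up HBr, so that no 5-endo capture of the planar cation is required. The closest known reaction types are the photoredox atom-transfer radical addition and radical–polar crossover oxyalkylation of styrenes with α-bromo carbonyl compounds, and the [3+2] annulations of alkenes with α-halo or 1,3-dicarbonyl radicals mediated by copper or by Mn(OAc)3 (trivalent manganese), here carried over to a β-hydroxy α-bromo imide as the C–C–O partner and an allene as the two-carbon partner. The carbinol centre (C2) is carried over from 11, and the new centre C3 is set in the radical addition, where allylic 1,3-strain holds the carbinol C–H in the plane of the acyl radical and the allene adds anti to the aryl group, which corresponds to the 2,3-trans ring. The step needs central attack on the allene, secured because only that gives a benzylic allyl radical; closure at CH2 and not at the benzylic end, secured by the primary conjugated position of bromine in 12 and the ready re-ionisation of any doubly activated benzylic ether; and the (Z)-benzylidene, secured because the aryl group turns toward the small CH2 terminus and away from the branched C3 when the allyl system becomes planar.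

**Step 7**
Reactants: 13 oxolane imide
Product: 14 [(2R,3S,4Z)-2-Ar-4-(Ar-methylidene)oxolan-3-yl]methanol
Conditions: LiBH4, MeOH (1 equiv), THF, 0 °C
Reagents that add atoms: none
Why: Reductive removal of the Evans auxiliary by hydride attack on the exocyclic imide carbonyl gives the primary alcohol without base, hence without epimerisation at C3 or migration of the benzylidene double bond (the C3 descriptor changes from R to S by priority only).

**Step 8**
Reactants: 14 oxolanyl methanol, 15 4-hydroxybenzoic acid
Product: 16 [(2R,3S,4Z)-2-Ar-4-(Ar-methylidene)oxolan-3-yl]methyl 4-hydroxybenzoate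
Conditions: PPh3, DIAD, THF, 0 °C to rt
Reagents that add atoms: none
Why: Mitsunobu esterification at a primary carbon, in which the carboxylic acid, far more acidic than the phenol of 15, is the oxygen that is alkylated, so the benzoate phenol needs no protecting group.

**Step 9**
Reactants: 16 bis-TIPS ester
Product: 17 [(2R,3S,4Z)-2-(4-hydroxy-3-methoxyphenyl)-4-[(4-hydroxy-3-methoxyphenyl)methylidene]oxolan-3-yl]methyl 4-hydroxybenzoate (target)
Conditions: TBAF, AcOH (1:1), THF, 0 °C
Reagents that add atoms: none
Why: Fluoride cleavage of the two aryl silyl ethers, buffered with acetic acid so that the freed phenols stay protonated and neither the benzoate ester nor the benzylic C2–O1 bond (opening through a para-quinone methide) is put at risk.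

**Compound list**

1 | vanillin (4-hydroxy-3-methoxybenzaldehyde) | COc1cc(C=O)ccc1O | starting material
2 | 3-methoxy-4-{[tri(propan-2-yl)silyl]oxy}benzaldehyde | COc1cc(C=O)ccc1O[Si](C(C)C)(C(C)C)C(C)C | intermediate
3 | racemic 1-(3-methoxy-4-{[tri(propan-2-yl)silyl]oxy}phenyl)prop-2-yn-1-ol | COc1cc(C(O)C#C)ccc1O[Si](C(C)C)(C(C)C)C(C)C | intermediate
4 | N-[1-(3-methoxy-4-{[tri(propan-2-yl)silyl]oxy}phenyl)prop-2-yn-1-yl]-2-nitrobenzenesulfonohydrazide (racemic, not isolated) | COc1cc(C(C#C)N(N)S(=O)(=O)c2ccccc2[N+](=O)[O-])ccc1O[Si](C(C)C)(C(C)C)C(C)C | intermediate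
5 | [1-(3-methoxy-4-{[tri(propan-2-yl)silyl]oxy}phenyl)prop-2-yn-1-yl]diazene (racemic, not isolated) | COc1cc(C(C#C)N=N)ccc1O[Si](C(C)C)(C(C)C)C(C)C | intermediate
6 | [2-methoxy-4-(propa-1,2-dien-1-yl)phenoxy]tri(propan-2-yl)silane | COc1cc(C=C=C)ccc1O[Si](C(C)C)(C(C)C)C(C)C | intermediate
7 | (R)-4-benzyl-1,3-oxazolidin-2-one | O=C1N[C@H](Cc2ccccc2)CO1 | starting material
8 | N-lithio (R)-4-benzyl-1,3-oxazolidin-2-one (not isolated) | [Li]N1[C@H](Cc2ccccc2)COC1=O | intermediate
9 | (R)-4-benzyl-3-(2-bromoacetyl)-1,3-oxazolidin-2-one | O=C(CBr)N1[C@H](Cc2ccccc2)COC1=O | intermediate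
10 | (Z)-dibutylboron enolate of 9 (not isolated) | CCCCB(CCCC)O/C(=C\Br)N1[C@H](Cc2ccccc2)COC1=O | intermediate
11 | (4R)-4-benzyl-3-[(2R,3S)-2-bromo-3-hydroxy-3-(3-methoxy-4-{[tri(propan-2-yl)silyl]oxy}phenyl)propanoyl]-1,3-oxazolidin-2-one | O[C@@H](c1ccc(O[Si](C(C)C)(C(C)C)C(C)C)c(OC)c1)[C@@H](Br)C(=O)N1[C@H](Cc2ccccc2)COC1=O | intermediate
12 | (4R)-4-benzyl-3-[(2R,3R)-2-[(1Z)-3-bromo-1-Ar-prop-1-en-2-yl]-3-hydroxy-3-Ar-propanoyl]-1,3-oxazolidin-2-one, Ar = 3-methoxy-4-{[tri(propan-2-yl)silyl]oxy}phenyl (not isolated) | COc1cc(/C=C(\CBr)[C@@H](C(=O)N2[C@H](Cc3ccccc3)COC2=O)[C@@H](O)c2ccc(O[Si](C(C)C)(C(C)C)C(C)C)c(OC)c2)ccc1O[Si](C(C)C)(C(C)C)C(C)C | intermediate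
13 | (4R)-4-benzyl-3-{[(2R,3R,4Z)-2-Ar-4-(Ar-methylidene)oxolan-3-yl]carbonyl}-1,3-oxazolidin-2-one, Ar as in 12 | COc1cc(/C=C2\CO[C@@H](c3ccc(O[Si](C(C)C)(C(C)C)C(C)C)c(OC)c3)[C@@H]2C(=O)N2[C@H](Cc3ccccc3)COC2=O)ccc1O[Si](C(C)C)(C(C)C)C(C)C | intermediate
14 | [(2R,3S,4Z)-2-Ar-4-(Ar-methylidene)oxolan-3-yl]methanol, Ar as in 12 | COc1cc(/C=C2\CO[C@@H](c3ccc(O[Si](C(C)C)(C(C)C)C(C)C)c(OC)c3)[C@@H]2CO)ccc1O[Si](C(C)C)(C(C)C)C(C)C | intermediate
15 | 4-hydroxybenzoic acid | O=C(O)c1ccc(O)cc1 | starting material
16 | [(2R,3S,4Z)-2-Ar-4-(Ar-methylidene)oxolan-3-yl]methyl 4-hydroxybenzoate, Ar as in 12 | COc1cc(/C=C2\CO[C@@H](c3ccc(O[Si](C(C)C)(C(C)C)C(C)C)c(OC)c3)[C@@H]2COC(=O)c2ccc(O)cc2)ccc1O[Si](C(C)C)(C(C)C)C(C)C | intermediate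
17 | [(2R,3S,4Z)-2-(4-hydroxy-3-methoxyphenyl)-4-[(4-hydroxy-3-methoxyphenyl)methylidene]oxolan-3-yl]methyl 4-hydroxybenzoate | COc1cc(/C=C2\CO[C@@H](c3ccc(O)c(OC)c3)[C@@H]2COC(=O)c2ccc(O)cc2)ccc1O | target

**Totals**

Total step count: 9. Longest linear sequence: 7 steps (steps 1, 2, 3, 6, 7, 8, 9).

**Steps most likely to fail**

Step 6 (proposed new method). What may go wrong: radical addition at a terminal allene carbon, low facial selectivity at C3, triplet-sensitised oligomerisation of the allene, or stalling at the open-chain bromide or closure at the benzylic end. The fallback uses known chemistry and reverses the order of bond formation: C–O by ionic alkylation first, then C–C by a 5-exo-dig radical cyclisation of the Ueno–Stork type. It sets out from 11 and 2. Corey–Fuchs olefination of 2 (CBr4, PPh3, CH2Cl2, 0 °C) gives [4-(2,2-dibromoethenyl)-2-methoxyphenoxy]tri(propan-2-yl)silane F1. Treatment with n-BuLi (THF, −78 °C) and then paraformaldehyde gives 3-Ar-prop-2-yn-1-ol F2. Cl3CCN with catalytic DBU gives 3-Ar-prop-2-yn-1-yl 2,2,2-trichloroacetimidate F3. Acid-catalysed etherification of the hydroxyl of 11 with F3 (TMSOTf cat., CH2Cl2, −20 °C, no base, so no retro-aldol or epoxide closure) gives the propargyl ether (4R)-4-benzyl-3-[(2R,3S)-2-bromo-3-Ar-3-(3-Ar-prop-2-yn-1-yloxy)propanoyl]-1,3-oxazolidin-2-one F4. Bu3SnH and AIBN (benzene, 80 °C, slow addition) then generate the same α-acyl radical, which should close onto the arylalkyne with the 2,3-trans ring favoured. If the benzylidene forms as a mixture, catalytic iodine in daylight should equilibrate it to the less strained Z isomer. The fallback comes back to the route at 13.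

Step 3. What may go wrong: ionisation of the electron-rich benzylic position during the Mitsunobu alkylation (ether or elimination products) and oligomerisation of the allene on warming. The fallback sets out from 3. Methyl chloroformate and pyridine (CH2Cl2, 0 °C) give methyl 1-Ar-prop-2-yn-1-yl carbonate F5. Pd2(dba)3 with PBu3 and ammonium formate (THF, rt) then ionises the carbonate at zerovalent palladium to an allenylpalladium species, which takes hydride from formate and releases the terminal allene. This formate hydrogenolysis of propargylic carbonates is a known allene synthesis. The fallback comes back to the route at 6.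

Step 8. What may go wrong: loss of chemoselectivity, with alkylation of the phenol of 15 and self-condensation of the acid. The fallback sets out from 14. Acylation with commercial 4-acetoxybenzoyl chloride (pyridine, DMAP cat., CH2Cl2, 0 °C) gives [(2R,3S,4Z)-2-Ar-4-(Ar-methylidene)oxolan-3-yl]methyl 4-acetoxybenzoate F6. Selective cleavage of the aryl acetate with hydrazine acetate (DMF, rt) leaves the alkyl benzoate and the silyl ethers intact. The fallback comes back to the route at 16.

**Further compounds**

F1 | step 6 | [4-(2,2-dibromoethenyl)-2-methoxyphenoxy]tri(propan-2-yl)silane | COc1cc(C=C(Br)Br)ccc1O[Si](C(C)C)(C(C)C)C(C)C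
F2 | step 6 | 3-(3-methoxy-4-{[tri(propan-2-yl)silyl]oxy}phenyl)prop-2-yn-1-ol | COc1cc(C#CCO)ccc1O[Si](C(C)C)(C(C)C)C(C)C
F3 | step 6 | 3-(3-methoxy-4-{[tri(propan-2-yl)silyl]oxy}phenyl)prop-2-yn-1-yl 2,2,2-trichloroacetimidate | COc1cc(C#CCOC(=N)C(Cl)(Cl)Cl)ccc1O[Si](C(C)C)(C(C)C)C(C)C
F4 | step 6 | (4R)-4-benzyl-3-[(2R,3S)-2-bromo-3-Ar-3-(3-Ar-prop-2-yn-1-yloxy)propanoyl]-1,3-oxazolidin-2-one, Ar = 3-methoxy-4-{[tri(propan-2-yl)silyl]oxy}phenyl | COc1cc(C#CCO[C@@H](c2ccc(O[Si](C(C)C)(C(C)C)C(C)C)c(OC)c2)[C@@H](Br)C(=O)N2[C@H](Cc3ccccc3)COC2=O)ccc1O[Si](C(C)C)(C(C)C)C(C)C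
F5 | step 3 | methyl 1-(3-methoxy-4-{[tri(propan-2-yl)silyl]oxy}phenyl)prop-2-yn-1-yl carbonate (racemic) | COc1cc(C(OC(=O)OC)C#C)ccc1O[Si](C(C)C)(C(C)C)C(C)C
F6 | step 8 | [(2R,3S,4Z)-2-Ar-4-(Ar-methylidene)oxolan-3-yl]methyl 4-acetoxybenzoate, Ar as in F4 | COc1cc(/C=C2\CO[C@@H](c3ccc(O[Si](C(C)C)(C(C)C)C(C)C)c(OC)c3)[C@@H]2COC(=O)c2ccc(OC(C)=O)cc2)ccc1O[Si](C(C)C)(C(C)C)C(C)C
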